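**Plan**

1. Retrosynthesis: after the sulfate S–O bond and the ester are removed, the C1–C(dienoate) and C2–C(butenyl) bonds are cut together. This leaves a cis-fused C1=C2–C3(Me)=C4 diene, a dienyl iodide and a butenylboronate. The diene is traced back through the C8–CH3 bond and a ring A 2-ene-1,4-diol to a quinone monoketal/2-silyloxybutadiene Diels–Alder adduct (C4a–C5 and C8–C8a bonds).
2. Forward: ring A is the former aromatic ring of 4-methoxy-2-methylphenol and ring B is closed by the Diels–Alder reaction. Ring B is then methylated at C8, ring A is taken to the diene, C7 is reduced and silylated, and both side chains are attached in one palladium-catalysed step before sulfation and saponification.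
3. Feature used by the key step: C1 (dienoic acid chain) and C2 (butenyl) are vicinal and cis, on the face of ring A that also carries H-4a and H-8a, and they sit next to the C3(Me)=C4 alkene. This is the pattern left by a 1,2-addition across C1=C2 of a ring A 1,3-diene.
4. Stereochemistry: C4a/C8a (cis, absolute) come from the catalytic enantioselective Diels–Alder step. C8 comes from lower-face methylation of the only α′-enolate of a ring B enone (a methyl carried in on the diene would end on the opposite face). C7 comes from equatorial hydride delivery once ring A is flat. C1 and C2 come from convex-face syn-carbopalladation and inner-sphere C–C coupling.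

Key step: step 17

Conventions: locants of all bicyclic compounds are those of the target (naphthalene numbering, C1 carrying the dienoate chain). The bicycle is viewed with the C4a–C8a bond vertical (C8a on top), ring A on the right and ring B on the left. "Lower face" is the face away from the viewer; H-4a and H-8a lie on it in every compound, and it is the convex face. The target is written as the free carboxylic acid and hydrogen sulfate.

Assumption: the (S)-oxazaborolidinium catalyst of step 3 is taken to give the enantiomer drawn for 5; if the sense proves to be the reverse, the (R)-catalyst is used and nothing else changes.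

**Route**

Step 1
Reactants: 1 4-methoxy-2-methylphenol
Product: 2 4,4-dimethoxy-2-methylcyclohexa-2,5-dien-1-one
Conditions: PhI(OAc)2, MeOH, 0 °C
Reagents that add atoms: methanol, CO
Why: Hypervalent-iodine oxidative dearomatisation of a p-methoxyphenol in methanol should trap the phenoxenium-type intermediate at the methoxy-bearing carbon and give the quinone monoketal.

Step 2
Reactants: 3 but-3-en-2-one
Product: 4 2-(triisopropylsilyloxy)buta-1,3-diene
Conditions: i-Pr3SiOTf, Et3N, CH2Cl2, 0 °C → rt
Reagents that add atoms: triisopropylsilyl trifluoromethanesulfonate, CC(C)[Si](C(C)C)(C(C)C)OS(=O)(=O)C(F)(F)F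
Why: Silyl enol ether formation by soft enolisation can only occur at the methyl group and gives the 2-silyloxydiene.

Step 3
Reactants: 2 4,4-dimethoxy-2-methylcyclohexa-2,5-dien-1-one; 4 2-(triisopropylsilyloxy)buta-1,3-diene
Product: 5 cis-fused adduct 1,1-dimethoxy-3-methyl-7-(triisopropylsilyloxy)-4a,5,8,8a-tetrahydronaphthalen-4(1H)-one, H-4a and H-8a on the lower face
Conditions: (S)-1-(2-methylphenyl)-3,3-diphenyltetrahydro-1H,3H-pyrrolo[1,2-c][1,3,2]oxazaborole·HN(SO2CF3)2 (20 mol %), CH2Cl2, −78 → −40 °C
Reagents that add atoms: none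
Why: Enantioselective Diels–Alder reaction under chiral oxazaborolidinium Lewis acid catalysis, a combination established for quinone monoketals and 2-silyloxydienes: the cation activates only the unsubstituted C=C, the diene CH2 next to C–OSi bonds to the enone β-carbon beside the ketal so that oxygen ends at C7, suprafacial addition fixes the cis fusion and the catalyst fixes its absolute sense.

Step 4
Reactants: 5 Diels–Alder adduct
Product: 6 1,1-dimethoxy-3-methyl-7-(triisopropylsilyloxy)-1,4,4a,5,8,8a-hexahydronaphthalen-4-ol, 4-OH on the upper face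
Conditions: NaBH4, CeCl3·7H2O, MeOH, −78 °C
Reagents that add atoms: none
Why: Luche 1,2-reduction with hydride arriving on the convex lower face removes the carbonyl that would make H-4a doubly acidic once the ring B enone exists; the C4 configuration is of no consequence because this oxygen is lost in step 11.

Step 5
Reactants: 6 allylic alcohol
Product: 7 1,1-dimethoxy-3-methyl-7-(triisopropylsilyloxy)-1,4,4a,5,8,8a-hexahydronaphthalen-4-yl pivalate
Conditions: t-BuCOCl, pyridine, DMAP (cat.), CH2Cl2, 0 → 40 °C
Reagents that add atoms: pivaloyl chloride, CC(C)(C)C(Cl)=O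
Why: DMAP-catalysed acylation gives an ester without α-hydrogens that withstands the oxidation and enolate steps and is removed by the hydride of step 10.

Step 6
Reactants: 7 silyl enol ether pivalate
Product: 8 ring B enone 1,1-dimethoxy-3-methyl-7-oxo-1,4,4a,7,8,8a-hexahydronaphthalen-4-yl pivalate (C5=C6)
Conditions: Pd(OAc)2 (10 mol %), O2 (1 atm), DMSO, 40 °C
Reagents that add atoms: none
Why: Saegusa–Ito oxidation: the enol ether transmetallates to divalent palladium at C6 and β-hydride elimination from C5 gives the C5=C6 enone, which leaves C8 as the only α′ position.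

Step 7
Reactants: 8 ring B enone
Product: 10 1,1-dimethoxy-3,8-dimethyl-7-oxo-1,4,4a,7,8,8a-hexahydronaphthalen-4-yl pivalate with 8-CH3 on the lower face, via lithium dienolate 9 (not isolated)
Conditions: LiN(i-Pr)2, THF, −78 °C; then MeI, −78 → −30 °C
Reagents that add atoms: iodomethane, CI
Why: Kinetic α′-deprotonation of the enone followed by enolate alkylation: iodomethane should reach C8 from the lower face, anti to the ketal carbon C1 on C8a, which places the methyl cis to H-8a.

Step 8
Reactants: 10 8-methyl enone
Product: 12 1,1-dimethoxy-3,8-dimethyl-7-(triisopropylsilyloxy)-1,4,4a,5,8,8a-hexahydronaphthalen-4-yl pivalate (C6=C7 enol ether), via lithium enolate 11 (not isolated)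
Conditions: LiBH(s-Bu)3 (L-Selectride), THF, −78 °C; then i-Pr3SiOTf, −78 → 0 °C
Reagents that add atoms: triisopropylsilyl trifluoromethanesulfonate, CC(C)[Si](C(C)C)(C(C)C)OS(=O)(=O)C(F)(F)F
Why: Conjugate reduction of the β-monosubstituted cyclohexenone by the bulky borohydride gives the C6=C7 enolate without touching C8, and O-silylation masks C7 at the ketone level for the hydride and titanium steps.

Step 9
Reactants: 12 ketal silyl enol ether
Product: 13 ring A enone 3,8-dimethyl-1-oxo-7-(triisopropylsilyloxy)-1,4,4a,5,8,8a-hexahydronaphthalen-4-yl pivalate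
Conditions: pyridinium p-toluenesulfonate (cat.), acetone/H2O, 0 °C → rt
Reagents that add atoms: water, O
Why: Acid-catalysed ketal hydrolysis: the allylic dimethyl ketal ionises far more readily than the triisopropylsilyl enol ether or the pivalate.

Step 10
Reactants: 13 ring A enone
Product: 14 3,8-dimethyl-7-(triisopropylsilyloxy)-1,4,4a,5,8,8a-hexahydronaphthalene-1,4-diol, both OH drawn on the upper face
Conditions: i-Bu2AlH (5 equiv), CH2Cl2, −78 → 0 °C
Reagents that add atoms: none
Why: Hydride 1,2-reduction of the enone and reductive cleavage of the pivalate in one operation give the 2-ene-1,4-diol; hydride is expected on the lower face at C1, but either C1 epimer serves because both carbinol centres become sp2 in step 11.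

Step 11
Reactants: 14 2-ene-1,4-diol
Product: 15 triisopropyl[(3,8-dimethyl-4a,5,8,8a-tetrahydronaphthalen-7-yl)oxy]silane (ring A C1=C2–C3(Me)=C4 diene, ring B C6=C7 enol ether)
Conditions: TiCl3, LiAlH4 (2:1), THF, 0 °C → reflux
Reagents that add atoms: none
Why: McMurry-type reductive 1,4-elimination of a 2-ene-1,4-diol by low-valent titanium cleaves both C–O bonds through an allylic radical and moves the alkene into the 1,3-diene; C4a and C8a are not involved.

Step 12
Reactants: 15 diene silyl enol ether
Product: 16 3,8-dimethyl-4a,5,6,8a-tetrahydronaphthalen-7(8H)-one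
Conditions: Bu4NF/AcOH (1:1), THF, 0 °C
Reagents that add atoms: none
Why: Fluoride desilylation with buffered protonation at C6 releases the ketone without exposing the C8 stereocentre to base.

Step 13
Reactants: 16 ketone
Product: 17 3,8-dimethyl-4a,5,6,7,8,8a-hexahydronaphthalen-7-ol, 7-OH on the lower face, cis to 8-CH3
Conditions: LiBH(s-Bu)3 (L-Selectride), THF, −78 °C
Reagents that add atoms: none
Why: Bulky borohydride reduction of a 2-methylcyclohexanone: with ring A flat the cis-fused ketone should sit in the chair with 8-CH3 equatorial and H-8a axial, so equatorial hydride attack gives the axial alcohol on the lower face.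

Step 14
Reactants: 17 alcohol
Product: 18 tert-butyl[(3,8-dimethyl-4a,5,6,7,8,8a-hexahydronaphthalen-7-yl)oxy]dimethylsilane
Conditions: t-BuMe2SiCl, imidazole, DMF, 40 °C
Reagents that add atoms: tert-butyldimethylsilyl chloride, CC(C)(C)[Si](C)(C)Cl
Why: Silylation under base catalysis protects the secondary alcohol, which could otherwise act as a hydride donor toward organopalladium species in step 17.

Step 15
Reactants: 19 but-2-yne
Product: 20 (Z)-2-(but-2-en-2-yl)-4,4,5,5-tetramethyl-1,3,2-dioxaborolane (the two methyls cis)
Conditions: pinacolborane, Cp2Zr(H)Cl (5 mol %), Et3N (10 mol %), neat, sealed tube, 60 °C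
Reagents that add atoms: pinacolborane, [H]B1OC(C)(C)C(C)(C)O1
Why: Zirconium-catalysed hydroboration adds H and B syn across the symmetrical alkyne, so no regiochemical question arises and the methyls end cis.

Step 16
Reactants: 21 ethyl (E)-4-oxobut-2-enoate
Product: 22 ethyl (2E,4E)-5-iodopenta-2,4-dienoate
Conditions: CrCl2, CHI3, THF, 0 °C
Reagents that add atoms: iodoform, IC(I)I
Why: Takai olefination of the aldehyde through a gem-dichromium species gives the E-alkenyl iodide and leaves the enoate alkene untouched.

Step 17
Reactants: 18 silyl-protected diene; 22 ethyl (2E,4E)-5-iodopenta-2,4-dienoate; 20 butenylboronate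
Product: 23 ethyl (2E,4E)-5-[2-((E)-but-2-en-2-yl)-7-(tert-butyldimethylsilyloxy)-3,8-dimethyl-1,2,4a,5,6,7,8,8a-octahydronaphthalen-1-yl]penta-2,4-dienoate, with both side chains, H-4a, H-8a, 8-CH3 and 7-O on the lower face
Conditions: Pd2(dba)3 (5 mol %), KF (3 equiv), 22 (1.5 equiv), 20 (2 equiv, added over 4 h), DMA, 40 °C
Reagents that add atoms: none
Why: Proposed new method: oxidative addition of 22 to phosphine-free zerovalent palladium is followed by syn insertion of the C1=C2 bond of 18 from the lower face, the dienyl group going to C1 and palladium to C2 as an η3-allyl over C2–C4; fluoride-assisted transmetallation with 20 and inner-sphere reductive elimination at C2 then deliver the butenyl group from the palladium face. The closest known reaction type is the palladium-catalysed three-component 1,2-difunctionalisation of terminal 1,3-dienes with alkenyl electrophiles and organoboron reagents, which has not been applied to a ring-fused trisubstituted cyclic diene. No ring is closed. C1 is set by the face of insertion, since ring B blocks the upper face of the cis-fused bicycle, and C2 by delivery from palladium, which places the two alkenyl groups cis. Regioselectivity rests on insertion at the less substituted alkene with palladium avoiding the methyl-bearing C3, and on coordination of the proximal alkene of the new dienyl chain, which should hold palladium at C2 rather than C4. The step also needs reductive elimination to outrun β-hydride loss from C4a and direct coupling of 22 with 20, for which the phosphine-free fluoride medium and slow addition of the boronate are the handles.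

Step 18
Reactants: 23 silyl ether ester
Product: 24 ethyl (2E,4E)-5-[2-((E)-but-2-en-2-yl)-7-hydroxy-3,8-dimethyl-1,2,4a,5,6,7,8,8a-octahydronaphthalen-1-yl]penta-2,4-dienoate
Conditions: Bu4NF, THF, 0 °C → rt
Reagents that add atoms: none
Why: Fluoride desilylation frees the C7 alcohol without affecting the dienoate or the three alkenes.

Step 19
Reactants: 24 hydroxy ester
Product: 25 ethyl (2E,4E)-5-[2-((E)-but-2-en-2-yl)-3,8-dimethyl-7-(sulfooxy)-1,2,4a,5,6,7,8,8a-octahydronaphthalen-1-yl]penta-2,4-dienoate
Conditions: SO3·pyridine (5 equiv), pyridine, 25 °C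
Reagents that add atoms: sulfur trioxide–pyridine complex, O=S(=O)=O.c1ccncc1
Why: O-Sulfation of the only hydroxyl with the mild SO3 donor occurs with retention at C7, the acid still being protected as its ester.

Step 20
Reactants: 25 sulfate ester
Product: 26 target, (2E,4E)-5-[2-((E)-but-2-en-2-yl)-3,8-dimethyl-7-(sulfooxy)-1,2,4a,5,6,7,8,8a-octahydronaphthalen-1-yl]penta-2,4-dienoic acid
Conditions: LiOH, THF/H2O, 0 → 25 °C; then cold aq. HCl to pH 2–3
Reagents that add atoms: lithium hydroxide, [Li+].[OH-]
Why: Saponification of the ethyl ester by acyl–oxygen cleavage; the anionic secondary alkyl sulfate is inert to hydroxide under these conditions and no stereocentre is touched.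

**Compound list**

1 | 4-methoxy-2-methylphenol | COc1ccc(O)c(C)c1 | starting material
2 | 4,4-dimethoxy-2-methylcyclohexa-2,5-dien-1-one | COC1(OC)C=CC(=O)C(C)=C1 | intermediate
3 | but-3-en-2-one | CC(=O)C=C | starting material
4 | 2-(triisopropylsilyloxy)buta-1,3-diene | C=CC(=C)O[Si](C(C)C)(C(C)C)C(C)C | intermediate
5 | cis-fused 1,1-dimethoxy-3-methyl-7-(triisopropylsilyloxy)-4a,5,8,8a-tetrahydronaphthalen-4(1H)-one | CC1=CC(OC)(OC)[C@@H]2CC(O[Si](C(C)C)(C(C)C)C(C)C)=CC[C@@H]2C1=O | intermediate
6 | 4-alcohol of 5 (4-OH upper face) | CC1=CC(OC)(OC)[C@@H]2CC(O[Si](C(C)C)(C(C)C)C(C)C)=CC[C@@H]2[C@@H]1O | intermediate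
7 | 4-pivalate of 6 | CC1=CC(OC)(OC)[C@@H]2CC(O[Si](C(C)C)(C(C)C)C(C)C)=CC[C@@H]2[C@@H]1OC(=O)C(C)(C)C | intermediate
8 | ring B enone, 1,1-dimethoxy-3-methyl-7-oxo-1,4,4a,7,8,8a-hexahydronaphthalen-4-yl pivalate | CC1=CC(OC)(OC)[C@@H]2CC(=O)C=C[C@@H]2[C@@H]1OC(=O)C(C)(C)C | intermediate
9 | lithium dienolate of 8 (C7–OLi, C7=C8, C5=C6) | CC1=CC(OC)(OC)[C@@H]2C=C(O[Li])C=C[C@@H]2[C@@H]1OC(=O)C(C)(C)C | intermediate (not isolated)
10 | 8-methyl enone (8-CH3 lower face) | CC1=CC(OC)(OC)[C@@H]2[C@@H](C)C(=O)C=C[C@@H]2[C@@H]1OC(=O)C(C)(C)C | intermediate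
11 | lithium enolate from conjugate reduction of 10 (C6=C7–OLi) | CC1=CC(OC)(OC)[C@@H]2[C@@H](C)C(O[Li])=CC[C@@H]2[C@@H]1OC(=O)C(C)(C)C | intermediate (not isolated)
12 | C6=C7 triisopropylsilyl enol ether, ketal, pivalate | CC1=CC(OC)(OC)[C@@H]2[C@@H](C)C(O[Si](C(C)C)(C(C)C)C(C)C)=CC[C@@H]2[C@@H]1OC(=O)C(C)(C)C | intermediate
13 | ring A enone, 3,8-dimethyl-1-oxo-7-(triisopropylsilyloxy)-1,4,4a,5,8,8a-hexahydronaphthalen-4-yl pivalate | CC1=CC(=O)[C@@H]2[C@@H](C)C(O[Si](C(C)C)(C(C)C)C(C)C)=CC[C@@H]2[C@@H]1OC(=O)C(C)(C)C | intermediate
14 | 3,8-dimethyl-7-(triisopropylsilyloxy)-1,4,4a,5,8,8a-hexahydronaphthalene-1,4-diol | CC1=C[C@H](O)[C@@H]2[C@@H](C)C(O[Si](C(C)C)(C(C)C)C(C)C)=CC[C@@H]2[C@@H]1O | intermediate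
15 | triisopropyl[(3,8-dimethyl-4a,5,8,8a-tetrahydronaphthalen-7-yl)oxy]silane | CC1=C[C@H]2CC=C(O[Si](C(C)C)(C(C)C)C(C)C)[C@H](C)[C@H]2C=C1 | intermediate
16 | 3,8-dimethyl-4a,5,6,8a-tetrahydronaphthalen-7(8H)-one | CC1=C[C@H]2CCC(=O)[C@H](C)[C@H]2C=C1 | intermediate
17 | 3,8-dimethyl-4a,5,6,7,8,8a-hexahydronaphthalen-7-ol (7-OH, 8-CH3 lower face) | CC1=C[C@H]2CC[C@H](O)[C@H](C)[C@H]2C=C1 | intermediate
18 | tert-butyldimethylsilyl ether of 17 | CC1=C[C@H]2CC[C@H](O[Si](C)(C)C(C)(C)C)[C@H](C)[C@H]2C=C1 | intermediate
19 | but-2-yne | CC#CC | starting material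
20 | (Z)-2-(but-2-en-2-yl)-4,4,5,5-tetramethyl-1,3,2-dioxaborolane | C/C=C(\C)B1OC(C)(C)C(C)(C)O1 | intermediate
21 | ethyl (E)-4-oxobut-2-enoate | CCOC(=O)/C=C/C=O | starting material
22 | ethyl (2E,4E)-5-iodopenta-2,4-dienoate | CCOC(=O)/C=C/C=C/I | intermediate
23 | ethyl ester and C7 silyl ether of the desulfated target | C/C=C(\C)[C@@H]1C(C)=C[C@H]2CC[C@H](O[Si](C)(C)C(C)(C)C)[C@H](C)[C@H]2[C@@H]1/C=C/C=C/C(=O)OCC | intermediate
24 | ethyl ester of the desulfated target (7-OH) | C/C=C(\C)[C@@H]1C(C)=C[C@H]2CC[C@H](O)[C@H](C)[C@H]2[C@@H]1/C=C/C=C/C(=O)OCC | intermediate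
25 | ethyl ester of the target (7-hydrogen sulfate) | C/C=C(\C)[C@@H]1C(C)=C[C@H]2CC[C@H](OS(=O)(=O)O)[C@H](C)[C@H]2[C@@H]1/C=C/C=C/C(=O)OCC | intermediate
26 | target CNP0450810.2 | C/C=C(\C)[C@@H]1C(C)=C[C@H]2CC[C@H](OS(=O)(=O)O)[C@H](C)[C@H]2[C@@H]1/C=C/C=C/C(=O)O | target

**Totals**

Total step count: 20. Longest linear sequence: 17 steps (steps 1, 3–14, 17–20).

**Steps most likely to fail**

Step 17 (three-component coupling). The η3-allyl intermediate may lose a β-hydrogen (H-4a or a methyl hydrogen) before transmetallation, may couple at C4, or may be by-passed by direct cross-coupling of 22 with 20; insertion beside the 8-methyl group may also lose facial control. The fallback makes the same two bonds in two stoichiometric organopalladium operations of known type. It sets out from 18 (with 22 and 19) and returns at 23. Diene 18 and iodide 22 are treated with one equivalent of Pd(dba)2 in THF at room temperature. Oxidative addition and carbopalladation of the diene then stop at the isolable iodo-bridged η3-allylpalladium dimer F1, the classical outcome when an organopalladium halide adds to a 1,3-diene without a coupling partner. Separately, but-2-yne 19 is hydrozirconated with Cp2Zr(H)Cl to (E)-but-2-en-2-yl(chloro)zirconocene F2. F2 is added to F1 in THF with maleic anhydride at −78 °C → rt; transmetallation and reductive elimination deliver the alkenyl group on the palladium-bearing face and should give 23.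

Step 11 (titanium-mediated diene formation). The allylic C–O bonds may be over-reduced to monoalkenes, the elimination may stop halfway, or the silyl enol ether may be cleaved by Lewis-acidic titanium species. The fallback avoids titanium, sets out from 13 and returns at 15. SmI2 in THF/MeOH at −78 °C removes the γ-pivaloyloxy group of enone 13 by reductive elimination; the dienolate is protonated at C2 to give the β,γ-unsaturated ketone F3. KN(SiMe3)2 and PhNTf2 in THF at −78 °C enolise F3 at the doubly activated C2 and give the dienyl triflate F4. Palladium-catalysed formate reduction (Pd(OAc)2, PPh3, Bu3N, HCO2H, DMF, 60 °C) then replaces the triflate by hydrogen and gives 15.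

Step 9 (ketal hydrolysis beside a silyl enol ether). The silyl enol ether may hydrolyse together with the ketal, or the new enone may epimerise at C8a through its dienol. The fallback gives up the masking of C7 and uses an oxidation-level detour; it sets out from 12 and returns at 16. Aqueous HCl in THF hydrolyses ketal and enol ether together to the keto-enone pivalate F5. i-Bu2AlH reduces both carbonyls and cleaves the pivalate to the triol F6, a mixture of C7 epimers. TiCl3/LiAlH4 converts the 2-ene-1,4-diol part into the diene and leaves the non-allylic C7 hydroxyl, giving the dienol F7. Dess–Martin periodinane buffered with NaHCO3 in CH2Cl2 oxidises F7 to ketone 16, which rejoins the route before the stereodefining reduction of step 13.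

**Further compounds**

F1 | step 17 | iodo-bridged η3-allylpalladium dimer from 18 and 22, written as the C2-bound monomer with palladium and the dienyl chain on the lower face | I[Pd][C@@H]1C(C)=C[C@H]2CC[C@H](O[Si](C)(C)C(C)(C)C)[C@H](C)[C@H]2[C@@H]1/C=C/C=C/C(=O)OCC
F2 | step 17 | (E)-but-2-en-2-yl(chloro)zirconocene | C/C=C(\C)[Zr](Cl)(C1C=CC=C1)C1C=CC=C1
F3 | step 11 | 3,8-dimethyl-7-(triisopropylsilyloxy)-4a,5,8,8a-tetrahydronaphthalen-1(2H)-one | CC1=C[C@H]2CC=C(O[Si](C(C)C)(C(C)C)C(C)C)[C@H](C)[C@H]2C(=O)C1
F4 | step 11 | 3,8-dimethyl-7-(triisopropylsilyloxy)-4a,5,8,8a-tetrahydronaphthalen-1-yl trifluoromethanesulfonate | CC1=C[C@H]2CC=C(O[Si](C(C)C)(C(C)C)C(C)C)[C@H](C)[C@H]2C(OS(=O)(=O)C(F)(F)F)=C1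
F5 | step 9 | 3,8-dimethyl-1,7-dioxo-1,4,4a,5,6,7,8,8a-octahydronaphthalen-4-yl pivalate | CC1=CC(=O)[C@@H]2[C@@H](C)C(=O)CC[C@@H]2[C@@H]1OC(=O)C(C)(C)C
F6 | step 9 | 3,8-dimethyl-1,4,4a,5,6,7,8,8a-octahydronaphthalene-1,4,7-triol, mixture of C7 epimers | CC1=C[C@H](O)[C@@H]2[C@@H](C)C(O)CC[C@@H]2[C@@H]1O
F7 | step 9 | 3,8-dimethyl-4a,5,6,7,8,8a-hexahydronaphthalen-7-ol, mixture of C7 epimers | CC1=C[C@H]2CCC(O)[C@H](C)[C@H]2C=C1
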